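Which flask holds the most mono adduct at 15 min, when maple, birch and larch are charged alike and differ in temperature?

the same everywhere: reagent 0.0648 M
- south-east: substrate 0.054 M; temperature 18 °C; run made earlier
- west: substrate 0.12 M; temperature 34 °C; run made earlier
- maple: substrate 0.081 M; temperature 40 °C; time 15 min
- birch: substrate 0.081 M; temperature 25 °C; time 15 min
- larch: substrate 0.081 M; temperature 10 °C; time 15 min

| run | time / min | mono adduct / % | substrate / % |
|---|---|---|---|
| south-east | 8.00 | 9 | 86 |
| south-east | 20.0 | 17 | 74 |
| south-east | 40.0 | 21 | 55 |
| south-east | 60.0 | 21 | 44 |
| west | 5.00 | 11 | 75 |
| west | 10.0 | 12 | 62 |
| west | 15.0 | 9 | 53 |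
| west | 20.0 | 8 | 46 |

(standard deviation of a reading: 1.5 percentage points)

- the flask that comes out highest in amount of mono adduct, in percent of the substrate charged, or "all alike" when all lie within 1.5 percentage points (maple / birch / larch / all alike)
- mono adduct at the end, in percent of the substrate charged, maple
- mono adduct at the end, in percent of the substrate charged, birch
- mono adduct at the end, in percent of the substrate charged, larch

- percent here means substrate units held: one side product counts as two
- steps that have been proposed: substrate + reagent -> mono adduct; reagent + mono adduct -> double product; reagent + double product -> tris adduct; substrate + mono adduct -> side product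

I turn the settings by hand, with every amount as a fraction of its charge.

Temperature comes first. The first reading of each run gives a starting loss of substrate per minute, 0.0175 min⁻¹ in south-east and 0.0500 min⁻¹ in west, and the reagent charge is the same in both. Mono adduct reads flat in south-east between 40.0 min and 60.0 min, where its ratio to substrate reads 0.424. Near its peak in west the ratio reads 0.194. So from south-east to west the loss grows and the ratio falls, with temperature and substrate charge changed together. Taking a constant factor per degree, maple's ratio is 0.144. This balance ratio, mono adduct over substrate where its making equals its two losses (a quasi-steady state), is what I carry.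

Substrate charge comes next. West holds more than south-east, and the substrate + mono adduct step grows with substrate, so my ratio mixes charge with temperature.

Time comes last. Mono adduct cannot exceed the substrate lost, and once it has climbed to the balance line, ratio times substrate left, I take it to follow that line down as substrate goes. I take substrate left as the exponential of the starting loss over 15 min, with that loss carried to each temperature by a constant factor per degree:

larch: ratio 0.628, substrate left 0.856, line 0.538, substrate lost 0.144

birch: ratio 0.301, substrate left 0.660, line 0.199, substrate lost 0.340

maple: ratio 0.144, substrate left 0.329, line 0.0474, substrate lost 0.671

Taking the smaller of the two figures in each, I expect birch highest. I expect maple to come down onto its line from above, so I read its figure as a low mark.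

The forecast also says birch, with 17% for maple, 18% for birch and 9.5% for larch. Its maple stands above my line and its larch below my substrate lost, and of birch against maple it says “the side reaction tips it slightly to birch”.

Highest comes out birch at 15.7%, with maple at 11.5% and larch at 9.68%. Maple lies 5.5 percentage points under the forecast and above my line. At 15.0 min maple makes mono adduct at 0.696 of the rate at which it uses it. Maple's ratio of mono adduct to substrate then stands at 0.292, above my balance ratio, which is the side on which mono adduct falls.

    substrate + reagent → mono adduct (k = 0.00680 M⁻¹ s⁻¹, Ea = 52.0 kJ mol⁻¹)
    reagent + mono adduct → double product (k = 0.00960 M⁻¹ s⁻¹, Ea = 56.0 kJ mol⁻¹)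
    reagent + double product → tris adduct (k = 0.0160 M⁻¹ s⁻¹, Ea = 64.0 kJ mol⁻¹)
    substrate + mono adduct → side product (k = 0.00990 M⁻¹ s⁻¹, Ea = 69.0 kJ mol⁻¹)
    (constants at 25 °C)

For a flask like maple kept at 55 °C, the same factor per degree puts the balance ratio at 0.0691, about half of maple's, so I expect less mono adduct than in maple. That flask gives 4.45%, with 19.7% of the substrate left.

The numbers in the tables were generated by integration for substances that don't exist; the scatter is artificial.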